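## Retrosynthetic overview

1. Ring numbering used throughout: C1 ketone, C2 (OMe), C3 (=CH), C4 (OH), C5 (farnesyl), C6 (Me). The enone is opened to the C1 silyl enol ether 22 (Saegusa–Ito retron).
2. 22 is disconnected at C1–C2 and C3–C4 into cyclobutanone 16 and 1-methoxyvinyllithium. The enabling feature is that C1 and C4 are 1,4-related across the C2=C3 enol ether and both carry oxygen; joining them gives a 2-silyloxycyclobutanone whose vicinal oxygens can hand over the silyl group and whose C4 alkoxide can expel C1 as a siloxyallyl anion.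
3. 16 comes from prochiral 3-farnesylcyclobutanone 9 by desymmetrising enolisation (sets C5), methylation (C6) and enolate hydroxylation (C4 oxygen).
4. 9 comes from farnesyl bromide, diethyl malonate and MeS(O)CH2SMe by a [3+1] cyclobutane construction.
5. Ring order: cyclobutane (step 4), then the cyclohexene (step 10) at the expense of the cyclobutane.

Key step: step 10

Remark: "farnesyl" means (2E,6E)-3,7,11-trimethyldodeca-2,6,10-trien-1-yl; the target's ring numbering is kept for the same atoms in the four-membered precursors.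

The lithium amide in step 6 is defined as the enantiomer that gives the (3S)-enol ether.

## Route

Step 1
Reactants: 1 (2E,6E)-farnesyl bromide; 2 diethyl malonate
Product: 3 diethyl 2-farnesylmalonate
Conditions: NaH, THF, 0 → 25 °C, excess 2
Reagents that add atoms: none
Why: Malonic ester alkylation (SN2 at the primary allylic bromide, excess malonate against dialkylation) should leave the E-alkenes untouched.

Step 2
Reactants: 3 diethyl 2-farnesylmalonate
Product: 4 2-farnesylpropane-1,3-diol
Conditions: LiAlH4, THF, 0 → 25 °C; aqueous NaOH work-up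
Reagents that add atoms: none
Why: Hydride reduction of both esters should give the prochiral 1,3-diol, isolated trisubstituted alkenes being inert.

Step 3
Reactants: 4 2-farnesylpropane-1,3-diol
Product: 5 1,3-dibromo-2-farnesylpropane
Conditions: CBr4, PPh3, CH2Cl2, 0 °C
Reagents that add atoms: carbon tetrabromide BrC(Br)(Br)Br
Why: The Appel reaction should convert both primary alcohols into bromides under neutral conditions that spare the alkenes.

Step 4
Reactants: 5 1,3-dibromo-2-farnesylpropane; 6 methyl methylthiomethyl sulfoxide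
Product: 8 3-farnesyl-1-(methylsulfinyl)-1-(methylthio)cyclobutane, via monoalkylated bromide 7 (not isolated)
Conditions: n-BuLi (two portions), THF, −70 → 25 °C
Reagents that add atoms: none
Why: Double alkylation of the formaldehyde dithioacetal S-oxide carbanion (an acyl-anion equivalent), the second event a 4-exo-tet closure, is the established [3+1] entry to 3-substituted cyclobutanone precursors.

Step 5
Reactants: 8 3-farnesyl-1-(methylsulfinyl)-1-(methylthio)cyclobutane
Product: 9 3-farnesylcyclobutan-1-one
Conditions: 2 M aqueous H2SO4, THF/Et2O, 0 → 25 °C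
Reagents that add atoms: water O
Why: Acid hydrolysis of a dithioacetal S-oxide is far faster than protonation of trisubstituted alkenes, so dilute acid should unmask only the ketone.

Step 6
Reactants: 9 3-farnesylcyclobutan-1-one
Product: 11 (3S)-3-farnesyl-1-(trimethylsilyloxy)cyclobut-1-ene, via lithium enolate 10 (not isolated)
Conditions: LiN[CH(Me)Ph]2 (whichever enantiomer delivers (3S)-11; from the C2-symmetric amine and n-BuLi), Me3SiCl (present from the start), THF, −100 °C
Reagents that add atoms: chlorotrimethylsilane C[Si](C)(C)Cl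
Why: Enantiotopic-proton-selective deprotonation of a 3-substituted cyclobutanone by a C2-symmetric chiral lithium amide with in situ silylation should set C5 under reagent control.

Step 7
Reactants: 11 (3S)-3-farnesyl-1-(trimethylsilyloxy)cyclobut-1-ene
Product: 13 (2R,3S)-2-methyl-3-farnesylcyclobutan-1-one, via benzyltrimethylammonium enolate 12 (not isolated)
Conditions: BnMe3NF (anhydrous), MeI (excess, present from the start), 4 Å molecular sieves, THF, −78 → 0 °C
Reagents that add atoms: iodomethane CI
Why: Fluoride-promoted desilylation should release the regiodefined quaternary ammonium enolate (regiospecific alkylation of a silyl enol ether), which is methylated at once by the MeI already present, before proton exchange can move the enolate, and anti to the adjacent farnesyl group to give the 2,3-trans ketone (C6 set by substrate control).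

Step 8
Reactants: 13 (2R,3S)-2-methyl-3-farnesylcyclobutan-1-one
Product: 15 (2S,3R,4R)-2-hydroxy-4-methyl-3-farnesylcyclobutan-1-one, via potassium enolate 14 (not isolated)
Conditions: KN(SiMe3)2, THF, −78 °C; 3-phenyl-2-(phenylsulfonyl)oxaziridine; NH4Cl (aq.)
Reagents that add atoms: 3-phenyl-2-(phenylsulfonyl)oxaziridine O=S(=O)(c1ccccc1)N1OC1c1ccccc1
Why: Kinetic deprotonation at the CH2 α-carbon and electrophilic enolate hydroxylation by the N-sulfonyloxaziridine anti to the neighbouring farnesyl group should give the all-trans acyloin.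

Step 9
Reactants: 15 (2S,3R,4R)-2-hydroxy-4-methyl-3-farnesylcyclobutan-1-one
Product: 16 (2S,3R,4R)-4-methyl-3-farnesyl-2-(triethylsilyloxy)cyclobutan-1-one
Conditions: Et3SiCl, imidazole, CH2Cl2, 0 °C
Reagents that add atoms: chlorotriethylsilane CC[Si](CC)(CC)Cl
Why: Standard silylation should fix the acyloin regiochemistry and supply the silyl group that the key step relays to the C1 oxygen.

Step 10
Reactants: 16 (2S,3R,4R)-4-methyl-3-farnesyl-2-(triethylsilyloxy)cyclobutan-1-one; 17 methyl vinyl ether
Product: 22 (1S,5R,6R)-3-methoxy-5-methyl-6-farnesyl-4-(triethylsilyloxy)cyclohex-3-en-1-ol, via 1-methoxyvinyllithium 18 (not isolated), via adduct alkoxide 19 (not isolated), via silyl-shifted alkoxide 20 (not isolated), via ring-opened allyllithium 21 (not isolated)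
Conditions: 17, t-BuLi, THF, −78 → 0 °C; 16 (slight deficit), −78 °C; then HMPA, −78 → 25 °C; pH 7 phosphate buffer
Reagents that add atoms: none
Why: Proposed new method: 1-methoxyvinyllithium 18 should add to the strained C1 carbonyl from the face opposite the C4–OSiEt3 and C6–Me groups, so the alkoxide of 19 is cis to the silyl ether and the Et3Si group can pass to it through a five-membered silicate (1,4 O-to-O shift) to give the C4 alkoxide 20. That alkoxide should drive retro-allylation of the C1–C4 bond (about 26 kcal/mol of ring strain released) to the tethered aldehyde/2-methoxy-1-siloxyallyl anion 21, whose C3 terminus recloses on the aldehyde; the closest known reaction type is the alkoxide-accelerated 1,3-shift of 2-vinylcyclobutanol salts to cyclohex-3-enols, here fed by a ketone addition and a silyl shift of the kind that generates Brook-type siloxyallyl anions. The six-membered ring closes 6-(enolendo)-exo-trig (formally a suprafacial 1,3-shift of C4 from C1 to C3), whereas reclosure at C1 only returns 20. The new C4 stereocentre is set in that closure by a Felkin–Anh chair with the C5 farnesyl and C6 methyl groups equatorial, farnesyl antiperiplanar to the forming C3–C4 bond and the aldehyde oxygen axial, which gives the 4,5-cis alcohol (a concerted shift with inversion at C4 of trans-configured 20 would give the same isomer); C5 and C6 are not touched. The step needs silylation of the C1 rather than the C4 oxygen and attack through C3 rather than C1: the first is secured by irreversible drain of 20 from the silyl-shift equilibrium, the second by strain, and the aldehyde stays masked as the cyclobutanol until the vinyllithium is spent. The product holds C1 as a regiodefined silyl enol ether, so the C2=C3 bond can be introduced without enolising toward C6.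

Step 11
Reactants: 22 (1S,5R,6R)-3-methoxy-5-methyl-6-farnesyl-4-(triethylsilyloxy)cyclohex-3-en-1-ol
Product: 23 (4R,5R,6R)-4-hydroxy-2-methoxy-6-methyl-5-farnesylcyclohex-2-en-1-one
Conditions: Pd(OAc)2 (stoichiometric), MeCN, 25 °C
Reagents that add atoms: none
Why: Saegusa–Ito oxidation: the divalent palladium enolate formed at C2 can undergo β-hydride elimination only toward C3 (C2 carries OMe and no hydrogen), giving the 2-methoxy enone and zerovalent palladium while the C4 alcohol and the chain alkenes stay as they are.

## Compound list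

1 | (2E,6E)-farnesyl bromide | BrC/C=C(\C)CC/C=C(\C)CCC=C(C)C | starting material
2 | diethyl malonate | CCOC(=O)CC(=O)OCC | starting material
3 | diethyl 2-farnesylmalonate | CCOC(=O)C(C/C=C(\C)CC/C=C(\C)CCC=C(C)C)C(=O)OCC | intermediate
4 | 2-farnesylpropane-1,3-diol | OCC(CO)C/C=C(\C)CC/C=C(\C)CCC=C(C)C | intermediate
5 | 1,3-dibromo-2-farnesylpropane | BrCC(CBr)C/C=C(\C)CC/C=C(\C)CCC=C(C)C | intermediate
6 | methyl methylthiomethyl sulfoxide | CS(=O)CSC | starting material
7 | 4-bromo-3-farnesyl-1-(methylsulfinyl)-1-(methylthio)butane (diastereomer mixture; not isolated) | CSC(CC(CBr)C/C=C(\C)CC/C=C(\C)CCC=C(C)C)S(C)=O | intermediate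
8 | 3-farnesyl-1-(methylsulfinyl)-1-(methylthio)cyclobutane (diastereomer mixture) | CSC1(S(C)=O)CC(C1)C/C=C(\C)CC/C=C(\C)CCC=C(C)C | intermediate
9 | 3-farnesylcyclobutan-1-one | O=C1CC(C1)C/C=C(\C)CC/C=C(\C)CCC=C(C)C | intermediate
10 | lithium (3S)-3-farnesylcyclobut-1-en-1-olate (not isolated) | [Li+].[O-]C1=C[C@@H](C/C=C(\C)CC/C=C(\C)CCC=C(C)C)C1 | intermediate
11 | (3S)-3-farnesyl-1-(trimethylsilyloxy)cyclobut-1-ene | C[Si](C)(C)OC1=C[C@@H](C/C=C(\C)CC/C=C(\C)CCC=C(C)C)C1 | intermediate
12 | benzyltrimethylammonium (3S)-3-farnesylcyclobut-1-en-1-olate (not isolated) | C[N+](C)(C)Cc1ccccc1.[O-]C1=C[C@@H](C/C=C(\C)CC/C=C(\C)CCC=C(C)C)C1 | intermediate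
13 | (2R,3S)-2-methyl-3-farnesylcyclobutan-1-one (Me and farnesyl trans) | O=C1[C@H](C)[C@@H](C/C=C(\C)CC/C=C(\C)CCC=C(C)C)C1 | intermediate
14 | potassium (3S,4R)-3-farnesyl-4-methylcyclobut-1-en-1-olate (not isolated) | [K+].[O-]C1=C[C@H](C/C=C(\C)CC/C=C(\C)CCC=C(C)C)[C@H]1C | intermediate
15 | (2S,3R,4R)-2-hydroxy-4-methyl-3-farnesylcyclobutan-1-one (OH and Me each trans to farnesyl) | O=C1[C@H](C)[C@@H](C/C=C(\C)CC/C=C(\C)CCC=C(C)C)[C@@H]1O | intermediate
16 | (2S,3R,4R)-4-methyl-3-farnesyl-2-(triethylsilyloxy)cyclobutan-1-one | O=C1[C@H](C)[C@@H](C/C=C(\C)CC/C=C(\C)CCC=C(C)C)[C@@H]1O[Si](CC)(CC)CC | intermediate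
17 | methyl vinyl ether | COC=C | starting material
18 | 1-methoxyvinyllithium (not isolated) | [Li]C(=C)OC | intermediate
19 | lithium (1R,2R,3R,4S)-1-(1-methoxyethenyl)-2-methyl-3-farnesyl-4-(triethylsilyloxy)cyclobutan-1-olate (O− cis to OSiEt3; not isolated) | [Li+].[O-][C@]1(C(OC)=C)[C@H](C)[C@@H](C/C=C(\C)CC/C=C(\C)CCC=C(C)C)[C@@H]1O[Si](CC)(CC)CC | intermediate
20 | lithium (1S,2R,3R,4R)-2-(1-methoxyethenyl)-3-methyl-4-farnesyl-2-(triethylsilyloxy)cyclobutan-1-olate (silyl group now on the tertiary oxygen; not isolated) | CC[Si](CC)(CC)O[C@]1(C(OC)=C)[C@H](C)[C@@H](C/C=C(\C)CC/C=C(\C)CCC=C(C)C)[C@@H]1[O-].[Li+] | intermediate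
21 | ring-opened (2R,3R)-2-farnesyl-3-methyl-4-(triethylsilyloxy)-5-methoxyhex-4-enal 6-lithio allyl anion (not isolated) | [Li+].[CH2-]\C(OC)=C(O[Si](CC)(CC)CC)/[C@H](C)[C@@H](C/C=C(\C)CC/C=C(\C)CCC=C(C)C)C=O | intermediate
22 | (1S,5R,6R)-3-methoxy-5-methyl-6-farnesyl-4-(triethylsilyloxy)cyclohex-3-en-1-ol (OH cis to farnesyl; Me trans to farnesyl) | CC[Si](CC)(CC)OC1=C(OC)C[C@H](O)[C@H](C/C=C(\C)CC/C=C(\C)CCC=C(C)C)[C@H]1C | intermediate
23 | (4R,5R,6R)-4-hydroxy-2-methoxy-6-methyl-5-farnesylcyclohex-2-en-1-one | COC1=C[C@H](O)[C@H](C/C=C(\C)CC/C=C(\C)CCC=C(C)C)[C@@H](C)C1=O | target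

## Step count and risks

Total step count: 11. Longest linear sequence: 11 steps (from 1).

Steps most likely to fail:

**Step 10 (Proposed new method).** The lithium alkoxide may not pass on the silyl group or may not fragment. The transient allyl anion may be quenched by proton transfer from C5–H or by surplus vinyllithium attacking the aldehyde. The C3–C4 closure may show poor facial selectivity. The fallback uses known reactions, sets out from 16 and comes back at 23. Addition of 18 to 16 with acetic acid quench at −78 °C should give the tertiary alcohol F1. Bu4NF buffered with AcOH should remove the silyl group to give the cis-diol F2. NaIO4 glycol cleavage of the C1–C4 bond should give the keto aldehyde F3, in which C5 and C6 are already in place. Bu3SnH/AIBN (O-stannyl ketyl from the aldehyde adding 6-endo to the β-carbon C3 of the 2-methoxy enone) should form C3–C4 and give the hydroxy ketone F4. Et3SiOTf/Et3N should give the bis-silyl compound F5 (enol ether toward the OMe-bearing carbon), Pd(OAc)2 the silyl-protected enone F6, and HF·pyridine the target 23.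

**Step 6.** The enantiotopic-proton discrimination may be incomplete, and the cyclobutanone enolate may self-condense before silylation. The fallback replaces reagent control by an auxiliary, sets out from 9 and comes back at 13, so it also bypasses step 7. Condensation of 9 with (S)-1-amino-2-(methoxymethyl)pyrrolidine (or its enantiomer, whichever delivers the 2R centre) should give the hydrazone F7. LiN(i-Pr)2 then MeI at −100 °C should give the trans-methylated hydrazone F8 (auxiliary-controlled face, matched with the anti-to-farnesyl preference). Two-phase aqueous oxalic acid should release 13.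

**Step 11.** The silyl enol ether may be protodesilylated to the saturated methoxy ketone before palladation, and divalent palladium may engage the trisubstituted alkenes. The fallback sets out from 22 and comes back at 23. PhSeCl at −78 °C should convert the silyl enol ether into the 2-phenylselanyl ketone F9. NaIO4/NaHCO3 should then oxidise selenium and trigger selenoxide syn-elimination, which can only take the C3 hydrogen, to give 23.

Further compounds
F1 | step 10 | (1R,2R,3R,4S)-1-(1-methoxyethenyl)-2-methyl-3-farnesyl-4-(triethylsilyloxy)cyclobutan-1-ol | O[C@]1(C(OC)=C)[C@H](C)[C@@H](C/C=C(\C)CC/C=C(\C)CCC=C(C)C)[C@@H]1O[Si](CC)(CC)CC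
F2 | step 10 | cis-1-(1-methoxyethenyl)-4-methyl-3-farnesylcyclobutane-1,2-diol | O[C@]1(C(OC)=C)[C@H](C)[C@@H](C/C=C(\C)CC/C=C(\C)CCC=C(C)C)[C@@H]1O
F3 | step 10 | (2R,3R)-2-farnesyl-5-methoxy-3-methyl-4-oxohex-5-enal | O=C[C@H](C/C=C(\C)CC/C=C(\C)CCC=C(C)C)[C@@H](C)C(=O)C(OC)=C
F4 | step 10 | (4S,5R,6R)-4-hydroxy-2-methoxy-6-methyl-5-farnesylcyclohexan-1-one (C2 epimers) | COC1C[C@H](O)[C@H](C/C=C(\C)CC/C=C(\C)CCC=C(C)C)[C@@H](C)C1=O
F5 | step 10 | triethylsilyl ether of 22 (1,4-bis(triethylsilyloxy)-2-methoxy-6-methyl-5-farnesylcyclohex-1-ene) | CC[Si](CC)(CC)OC1=C(OC)C[C@H](O[Si](CC)(CC)CC)[C@H](C/C=C(\C)CC/C=C(\C)CCC=C(C)C)[C@H]1C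
F6 | step 10 | (4R,5R,6R)-2-methoxy-6-methyl-5-farnesyl-4-(triethylsilyloxy)cyclohex-2-en-1-one | COC1=C[C@H](O[Si](CC)(CC)CC)[C@H](C/C=C(\C)CC/C=C(\C)CCC=C(C)C)[C@@H](C)C1=O
F7 | step 6 | 3-farnesylcyclobutanone (S)-2-(methoxymethyl)pyrrolidin-1-yl hydrazone | COC[C@@H]1CCCN1N=C1CC(C1)C/C=C(\C)CC/C=C(\C)CCC=C(C)C
F8 | step 6 | (2R,3S)-2-methyl-3-farnesylcyclobutanone (S)-2-(methoxymethyl)pyrrolidin-1-yl hydrazone | COC[C@@H]1CCCN1N=C1[C@H](C)[C@@H](C/C=C(\C)CC/C=C(\C)CCC=C(C)C)C1
F9 | step 11 | (4S,5R,6R)-4-hydroxy-2-methoxy-6-methyl-2-(phenylselanyl)-5-farnesylcyclohexan-1-one (C2 epimers) | COC1([Se]c2ccccc2)C[C@H](O)[C@H](C/C=C(\C)CC/C=C(\C)CCC=C(C)C)[C@@H](C)C1=O
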